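**Plan**

1. The retrosynthesis cuts the two bonds from ring A of the flavan (C8 and C6) to the benzylic methines. Both side units are identical in constitution and configuration, so the target falls into (+)-afzelechin and two copies of one tetrahydrofuran electrophile, and ring A needs no regiocontrol.
2. Three features make this possible: each methine carries a 4-hydroxyphenyl group and can become the terminus of a para-quinone methide; ring A is a phloroglucinol-type ring whose C6 and C8 each lie between two oxygens; and the C4 aroyl ketone of each tetrahydrofuran sits 1,3 to the methine, so a CO2 bridge (β-keto-γ-lactone, C4–C(=O)–O–CH) can act as an internal leaving group and be lost again as CO2.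
3. The electrophile is cut further at the CO2 bridge, the C4–aroyl bond, the C2–aryl bond and the C3–CH bond, back to a trans-5-aryl-γ-lactone-4-carboxylic acid from an Evans aldol reaction.
4. Forward: the γ-lactone is made first and its C3 side chain added; the lactone becomes the 2-aryl tetrahydrofuran (O1–C2–C3–C4–C5); the C4 ketone and then the temporary lactone ring are built; ring A is alkylated twice in one operation (C8, then C6); ten benzyl ethers are removed.
5. Stereochemistry: C4 and C5 come from the oxazolidinone auxiliary, C3 from enolate attack anti to the C4 carboxylate, C2 from hydride attack anti to the C3 substituent, both methines from arylation on the face opposite the tethered carboxylate, and flavan C2/C3 from (+)-afzelechin.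

Key step: step 10

Remark: the tetrahydrofuran (and its lactone precursors) is numbered O1, C2 (lactone carbonyl, later the carbon with the 2,4-dioxygenated aryl group), C3 (side chain), C4 (carboxyl, later aroyl), C5 (4-oxyphenyl). "Methine" or "carbinol carbon" is the exocyclic benzylic carbon on C3.

Assumption: (+)-afzelechin and 1-bromo-2,4-bis(benzyloxy)benzene are bought; the bromide is otherwise one benzylation away from 4-bromoresorcinol.

Remark: step 4 gives both epimers at the carbinol carbon. They are carried together because this centre becomes trigonal in step 10.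

**Route**

Step 1
Reactants: 1 (S)-4-benzyl-2-oxazolidinone; 2 methyl 4-chloro-4-oxobutanoate
Product: 3 (S)-4-benzyl-3-(4-methoxy-4-oxobutanoyl)oxazolidin-2-one
Conditions: n-BuLi, THF, −78 °C; then 2, −78 to 0 °C
Reagents that add atoms: none
Why: N-acylation of the lithiated oxazolidinone by the acid chloride is the standard preparation of an Evans imide and touches no stereocentre.

Step 2
Reactants: 3 imide; 4 4-(benzyloxy)benzaldehyde
Product: 6 trans-lactone imide (4S,5S), via syn-aldol adduct 5 (not isolated)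
Conditions: Bu2BOTf, i-Pr2NEt, CH2Cl2, 0 °C; 4, −78 to 0 °C; pH 7 buffer, MeOH, H2O2; then TsOH·H2O (cat.), CH2Cl2, rt
Reagents that add atoms: none
Why: The Evans syn-aldol reaction through the (Z)-boron enolate and a chair transition state should set C4 and C5 under auxiliary control, and the γ-hydroxy ester then closes to the 4,5-trans lactone.

Step 3
Reactants: 6 trans-lactone imide
Product: 7 (4S,5S)-5-[4-(benzyloxy)phenyl]-2-oxotetrahydrofuran-4-carboxylic acid
Conditions: LiOH, H2O2, THF/H2O, 0 °C; Na2SO3; HCl to pH 2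
Reagents that add atoms: hydrogen peroxide (as LiOOH), OO
Why: Lithium hydroperoxide should cleave the exocyclic imide carbonyl selectively (standard auxiliary removal); any opened lactone re-closes on acidification, and no stereocentre is touched.

Step 4
Reactants: 7 lactone acid; 8 4-[(tert-butyldimethylsilyl)oxy]benzaldehyde
Product: 9 (3R,4S,5S)-5-[4-(benzyloxy)phenyl]-3-[{4-[(tert-butyldimethylsilyl)oxy]phenyl}(hydroxy)methyl]-2-oxotetrahydrofuran-4-carboxylic acid (both carbinol epimers)
Conditions: LiN(SiMe3)2 (2.2 equiv), THF, −78 °C; then 8, −78 °C; AcOH, −78 °C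
Reagents that add atoms: none
Why: The carboxylate–lactone enolate dianion should add to the aldehyde (lactone aldol) from the face anti to the C4 carboxylate, which sets C3 trans to C4.

Step 5
Reactants: 9 aldol acid; 10 1-bromo-2,4-bis(benzyloxy)benzene
Product: 12 lactol acid (C2 hemiketal carrying the 2,4-bis(benzyloxy)phenyl group), via aryllithium 11 (not isolated)
Conditions: 10 (3.4 equiv), n-BuLi, THF, −78 °C; then 9, −78 °C; NH4Cl (aq)
Reagents that add atoms: none
Why: After bromine–lithium exchange, 1,2-addition of the aryllithium to the lactone carbonyl should stop at the lithium hemiketal alkoxide, while the lithium carboxylate at C4 is inert at −78 °C.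

Step 6
Reactants: 12 lactol acid
Product: 13 tetrahydrofuran acid (2R,3R,4S,5S): C2 2,4-bis(benzyloxy)phenyl, C3 CH(OH)[4-(silyloxy)phenyl], C4 CO2H, C5 4-(benzyloxy)phenyl
Conditions: Et3SiH, BF3·OEt2, CH2Cl2, −78 °C; NaHCO3 (aq)
Reagents that add atoms: none
Why: In this ionic hydrogenation the aryl-stabilised cyclic oxocarbenium ion should take hydride on the face anti to the C3 substituent, which places the C2 aryl group cis to C3 and to the C5 aryl group; the much less stabilised benzylic carbinol should not ionise at −78 °C.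

Step 7
Reactants: 13 tetrahydrofuran acid
Product: 14 N-methoxy-N-methyl amide of 13 (2R,3R,4S,5S)
Conditions: MeNH(OMe)·HCl, EDC·HCl, HOBt, i-Pr2NEt, CH2Cl2, 0 °C to rt
Reagents that add atoms: N,O-dimethylhydroxylamine hydrochloride, CNOC.Cl
Why: Carbodiimide amide coupling gives the Weinreb amide; the carbinol and the C4 carboxyl are trans on the ring, so lactonisation cannot compete.

Step 8
Reactants: 14 Weinreb amide; 10 1-bromo-2,4-bis(benzyloxy)benzene
Product: 16 ketone (2R,3R,4S,5S) carrying the 2,4-bis(benzyloxy)benzoyl group on C4, via arylmagnesium bromide 15 (not isolated)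
Conditions: 10 (3 equiv), Mg turnings, I2 (cat.), THF, 50 °C; then 14, THF, 0 °C to rt; NH4Cl (aq)
Reagents that add atoms: none
Why: In this Weinreb ketone synthesis the first equivalent of the aryl Grignard reagent deprotonates the carbinol and the second forms the stable magnesium-chelated tetrahedral adduct, which should release the aryl ketone only on work-up.

Step 9
Reactants: 16 ketone
Product: 18 cis-fused β-keto-γ-lactone (2R,3S,4R,5R; both epimers at the methine), via imidazole-1-carboxylate 17 (not isolated)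
Conditions: 1,1'-carbonyldiimidazole (1.1 equiv), THF, 0 °C to rt; then LiN(SiMe3)2 (2.2 equiv), −78 to −20 °C; NH4Cl (aq)
Reagents that add atoms: 1,1'-carbonyldiimidazole, O=C(n1ccnc1)n1ccnc1
Why: The carbinol is converted into its imidazole-1-carboxylate and the C4 ketone enolate is C-acylated intramolecularly (Dieckmann-type Claisen acylation, 5-exo-trig); this can only give the cis-fused lactone, the new carbonyl lying on the face of the side chain and the aroyl group on the other face.

Step 10
Reactants: 18 β-keto-γ-lactone (2.3 equiv); 19 (+)-afzelechin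
Product: 23 deca-O-benzyl ether of the target, via quinone methide acid 20 (not isolated), via mono-adduct 21 (not isolated), via bis(keto acid) 22 (not isolated)
Conditions: Bu4NF (5 equiv), THF/DMF, −40 to 0 °C, argon; then AcOH, 40 °C
Reagents that add atoms: none
Why: Proposed new method: fluoride cleaves the aryl silyl ether of 18, the phenoxide expels the lactone oxygen by 1,6-elimination to give para-quinone methide 20 whose carboxylate is still bound to C4 on the Re face of the methine, and the ring A phenoxide of afzelechin adds through C8 and then, on mono-adduct 21, through C6 to give 22, which loses two CO2 on acidification; the closest known reaction types are the fluoride-triggered generation of para-quinone methides from para-silyloxybenzyl esters followed by 1,6-addition of phenols (Friedel–Crafts type) and the decarboxylation of β-keto acids. No ring is closed; the γ-lactone, the temporary ring, is opened. Each new methine stereocentre (S) should arise by attack on the Si face, anti to the anionic carboxylate that has just left and is held on C4, where it screens and repels the anionic nucleophile; C4 is restored by thermodynamic protonation of the enol, the aroyl group ending trans to both ring neighbours. The step needs C- over O-alkylation (aryl ether adducts and lactone re-closure revert by the same 1,6-elimination, the C–C bond does not) and chemoselective ionisation (only the unmasked phenol can form a quinone methide; the benzyl-protected benzylic ethers at C2 and C5 cannot), but no regiocontrol, because C6 and C8 receive the identical unit.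

Step 11
Reactants: 23 deca-O-benzyl ether
Product: 24 target
Conditions: H2 (1 atm), Pd(OH)2 on carbon, THF/MeOH, rt
Reagents that add atoms: none
Why: Hydrogenolysis should remove the ten aryl benzyl ethers faster than it attacks the aryl ketones or the cyclic benzylic ethers, and no stereocentre is touched.

**Compound list**

1 | (S)-4-benzyl-2-oxazolidinone | O=C1N[C@@H](Cc2ccccc2)CO1 | starting material
2 | methyl 4-chloro-4-oxobutanoate | COC(=O)CCC(Cl)=O | starting material
3 | (S)-4-benzyl-3-(4-methoxy-4-oxobutanoyl)oxazolidin-2-one | COC(=O)CCC(=O)N1[C@@H](Cc2ccccc2)COC1=O | intermediate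
4 | 4-(benzyloxy)benzaldehyde | O=Cc1ccc(OCc2ccccc2)cc1 | starting material
5 | syn-aldol adduct, methyl (3S,4S)-3-{[(S)-4-benzyl-2-oxooxazolidin-3-yl]carbonyl}-4-[4-(benzyloxy)phenyl]-4-hydroxybutanoate | O=C(N1[C@@H](Cc2ccccc2)COC1=O)[C@H]([C@H](O)c1ccc(OCc2ccccc2)cc1)CC(=O)OC | intermediate
6 | trans-lactone imide, (S)-4-benzyl-3-{[(4S,5S)-5-[4-(benzyloxy)phenyl]-2-oxotetrahydrofuran-4-yl]carbonyl}oxazolidin-2-one | O=C(N1[C@@H](Cc2ccccc2)COC1=O)[C@H]1CC(=O)O[C@@H]1c1ccc(OCc2ccccc2)cc1 | intermediate
7 | (4S,5S)-5-[4-(benzyloxy)phenyl]-2-oxotetrahydrofuran-4-carboxylic acid (4,5-trans) | O=C(O)[C@H]1CC(=O)O[C@@H]1c1ccc(OCc2ccccc2)cc1 | intermediate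
8 | 4-[(tert-butyldimethylsilyl)oxy]benzaldehyde | O=Cc1ccc(O[Si](C)(C)C(C)(C)C)cc1 | starting material
9 | (3R,4S,5S)-5-[4-(benzyloxy)phenyl]-3-[{4-[(tert-butyldimethylsilyl)oxy]phenyl}(hydroxy)methyl]-2-oxotetrahydrofuran-4-carboxylic acid (3,4-trans, 4,5-trans; both carbinol epimers) | O=C(O)[C@H]1[C@H](C(O)c2ccc(O[Si](C)(C)C(C)(C)C)cc2)C(=O)O[C@@H]1c1ccc(OCc2ccccc2)cc1 | intermediate
10 | 1-bromo-2,4-bis(benzyloxy)benzene | Brc1ccc(OCc2ccccc2)cc1OCc1ccccc1 | starting material
11 | 2,4-bis(benzyloxy)phenyllithium | [Li]c1ccc(OCc2ccccc2)cc1OCc1ccccc1 | intermediate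
12 | lactol acid: (3R,4S,5S) acid 9 with C2 as hemiketal carbon bearing OH and 2,4-bis(benzyloxy)phenyl (both anomers, both carbinol epimers) | O=C(O)[C@H]1[C@H](C(O)c2ccc(O[Si](C)(C)C(C)(C)C)cc2)C(O)(c2ccc(OCc3ccccc3)cc2OCc2ccccc2)O[C@@H]1c1ccc(OCc2ccccc2)cc1 | intermediate
13 | tetrahydrofuran acid (2R,3R,4S,5S): C2 2,4-bis(benzyloxy)phenyl, C3 CH(OH)[4-(tert-butyldimethylsilyloxy)phenyl], C4 CO2H, C5 4-(benzyloxy)phenyl; 2,3-cis, 3,4-trans, 4,5-trans; both carbinol epimers | O=C(O)[C@H]1[C@H](C(O)c2ccc(O[Si](C)(C)C(C)(C)C)cc2)[C@H](c2ccc(OCc3ccccc3)cc2OCc2ccccc2)O[C@@H]1c1ccc(OCc2ccccc2)cc1 | intermediate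
14 | N-methoxy-N-methyl amide of 13 (2R,3R,4S,5S) | CON(C)C(=O)[C@H]1[C@H](C(O)c2ccc(O[Si](C)(C)C(C)(C)C)cc2)[C@H](c2ccc(OCc3ccccc3)cc2OCc2ccccc2)O[C@@H]1c1ccc(OCc2ccccc2)cc1 | intermediate
15 | 2,4-bis(benzyloxy)phenylmagnesium bromide | Br[Mg]c1ccc(OCc2ccccc2)cc1OCc1ccccc1 | intermediate
16 | ketone (2R,3R,4S,5S): as 13 but carrying a 2,4-bis(benzyloxy)benzoyl group on C4 in place of CO2H; both carbinol epimers | O=C(c1ccc(OCc2ccccc2)cc1OCc1ccccc1)[C@H]1[C@H](C(O)c2ccc(O[Si](C)(C)C(C)(C)C)cc2)[C@H](c2ccc(OCc3ccccc3)cc2OCc2ccccc2)O[C@@H]1c1ccc(OCc2ccccc2)cc1 | intermediate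
17 | imidazole-1-carboxylate of the carbinol of 16 | O=C(c1ccc(OCc2ccccc2)cc1OCc1ccccc1)[C@H]1[C@H](C(OC(=O)n2ccnc2)c2ccc(O[Si](C)(C)C(C)(C)C)cc2)[C@H](c2ccc(OCc3ccccc3)cc2OCc2ccccc2)O[C@@H]1c1ccc(OCc2ccccc2)cc1 | intermediate
18 | β-keto-γ-lactone (2R,3S,4R,5R): tetrahydrofuran of 16 bearing a C(=O)–O bridge from C4 to the methine oxygen, cis-fused; lactone carbonyl and the C2 and C5 aryl groups on one face, aroyl group on the other; both epimers at the methine | O=C(c1ccc(OCc2ccccc2)cc1OCc1ccccc1)[C@@]12C(=O)OC(c3ccc(O[Si](C)(C)C(C)(C)C)cc3)[C@@H]1[C@H](c1ccc(OCc3ccccc3)cc1OCc1ccccc1)O[C@@H]2c1ccc(OCc2ccccc2)cc1 | intermediate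
19 | (+)-afzelechin, (2R,3S)-2-(4-hydroxyphenyl)chroman-3,5,7-triol | Oc1cc(O)c2c(c1)O[C@H](c1ccc(O)cc1)[C@@H](O)C2 | starting material
20 | quinone methide acid: desilylated, ring-opened 18; C3 carries the (4-oxocyclohexa-2,5-dien-1-ylidene)methyl group, C4 carries CO2H (cis to that group) and the aroyl group; drawn as the free acid | O=C(c1ccc(OCc2ccccc2)cc1OCc1ccccc1)[C@@]1(C(=O)O)[C@H](C=C2C=CC(=O)C=C2)[C@H](c2ccc(OCc3ccccc3)cc2OCc2ccccc2)O[C@@H]1c1ccc(OCc2ccccc2)cc1 | intermediate
21 | mono-adduct: (+)-afzelechin carrying at C8 the (S)-methine unit whose C4 still bears CO2H (the C6 isomer converges on 22) | Oc1cc(O)c2c(c1[C@H](c1ccc(O)cc1)[C@H]1[C@](C(=O)O)(C(=O)c3ccc(OCc4ccccc4)cc3OCc3ccccc3)[C@@H](c3ccc(OCc4ccccc4)cc3)O[C@H]1c1ccc(OCc3ccccc3)cc1OCc1ccccc1)O[C@H](c1ccc(O)cc1)[C@@H](O)C2 | intermediate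
22 | bis(keto acid): 23 bearing a CO2H group on C4 of each tetrahydrofuran, cis to the C3 side chain | O=C(c1ccc(OCc2ccccc2)cc1OCc1ccccc1)[C@@]1(C(=O)O)[C@H]([C@@H](c2ccc(O)cc2)c2c(O)c3c(c([C@H](c4ccc(O)cc4)[C@H]4[C@](C(=O)O)(C(=O)c5ccc(OCc6ccccc6)cc5OCc5ccccc5)[C@@H](c5ccc(OCc6ccccc6)cc5)O[C@H]4c4ccc(OCc5ccccc5)cc4OCc4ccccc4)c2O)O[C@H](c2ccc(O)cc2)[C@@H](O)C3)[C@H](c2ccc(OCc3ccccc3)cc2OCc2ccccc2)O[C@@H]1c1ccc(OCc2ccccc2)cc1 | intermediate
23 | deca-O-benzyl ether of the target: benzyl ethers on the four 2,4-dioxygenated rings and on the two C5 aryl rings; the two methine 4-hydroxyphenyl groups and all afzelechin hydroxyls free; configuration as in 24 | O=C(c1ccc(OCc2ccccc2)cc1OCc1ccccc1)[C@H]1[C@H]([C@@H](c2ccc(O)cc2)c2c(O)c3c(c([C@H](c4ccc(O)cc4)[C@H]4[C@H](C(=O)c5ccc(OCc6ccccc6)cc5OCc5ccccc5)[C@@H](c5ccc(OCc6ccccc6)cc5)O[C@H]4c4ccc(OCc5ccccc5)cc4OCc4ccccc4)c2O)O[C@H](c2ccc(O)cc2)[C@@H](O)C3)[C@H](c2ccc(OCc3ccccc3)cc2OCc2ccccc2)O[C@@H]1c1ccc(OCc2ccccc2)cc1 | intermediate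
24 | target (CNP0225367.3) | O=C(c1ccc(O)cc1O)[C@H]1[C@H]([C@@H](c2ccc(O)cc2)c2c(O)c3c(c([C@H](c4ccc(O)cc4)[C@H]4[C@H](C(=O)c5ccc(O)cc5O)[C@@H](c5ccc(O)cc5)O[C@H]4c4ccc(O)cc4O)c2O)O[C@H](c2ccc(O)cc2)[C@@H](O)C3)[C@H](c2ccc(O)cc2O)O[C@@H]1c1ccc(O)cc1 | target

Total step count: 11. Longest linear sequence: 11 steps (1 to 24).

**Steps most likely to fail**

Step 10. The facial selectivity at the methine may be poor: the C2 aryl group, cis to the side chain, crowds the Si face, and a bridging cation could deliver the phenoxide to the Re face. The quinone methide may also tautomerise to the 4-hydroxystyryl isomer, which destroys the C3 stereocentre. Fallback, from 16 back to 23: 16 is desilylated (HF·pyridine, THF, 0 °C) to the para-hydroxybenzylic alcohol F1. F1 (2.3 equiv) and 19 are then joined under chiral phosphoric acid catalysis (the BINOL-derived 3,3'-bis(2,4,6-triisopropylphenyl) phosphoric acid, 10 mol %, CH2Cl2, 4 Å molecular sieves, 0 °C). This is the known acid-catalysed dehydration to a free para-quinone methide followed by catalyst-controlled 1,6-addition of a phenol ring; the catalyst antipode that sends ring A to the Si face is used. The product is 23.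

Step 9. The imidazole-1-carboxylate may be lost by ionisation of the electron-rich benzylic C–O bond (decarboxylative N-benzylation), or the enolate may be acylated on oxygen. Fallback, from 16 back to 23: 16 is treated first with Ms2O and Et3N in CH2Cl2 at −40 °C and then DBU, which should give the donor–acceptor cyclopropyl ketone F2 by 3-exo C-alkylation of the C4 enolate (the classical closure of a ketone that has a leaving group on the γ-carbon). F2 (2.3 equiv) and 19 in the presence of Sc(OTf)3 (10 mol %) in CH2Cl2 should give the bis-silyl ether F3 by Friedel–Crafts opening of the cyclopropane at the donor carbon, which proceeds by inversion. HF·pyridine then gives 23.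

Step 11. Over-reduction may occur once the phenols are free: hydrogenolysis of the cyclic benzylic C–O bonds (C2–O1 and C5–O1 of the tetrahydrofurans, C2–O1 of the flavan) or reduction of the aryl ketones. Fallback, from 23 to 24: 23 is debenzylated by BCl3 in the presence of pentamethylbenzene in CH2Cl2 at −78 °C, a Lewis-acid cleavage in which the scavenger traps the benzyl cations. This fallback makes no new compound (F0).

**Further compounds**

F1 | step 10 | para-hydroxybenzylic alcohol: 16 in which the silyl ether is replaced by a free phenol | O=C(c1ccc(OCc2ccccc2)cc1OCc1ccccc1)[C@H]1[C@H](C(O)c2ccc(O)cc2)[C@H](c2ccc(OCc3ccccc3)cc2OCc2ccccc2)O[C@@H]1c1ccc(OCc2ccccc2)cc1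
F2 | step 9 | cyclopropyl ketone: 3-oxabicyclo[3.1.0]hexane bearing the 2,4-bis(benzyloxy)benzoyl group on C1, 4-(benzyloxy)phenyl on C2, 2,4-bis(benzyloxy)phenyl on C4 (both cis to the cyclopropane) and 4-(tert-butyldimethylsilyloxy)phenyl exo on C6 | O=C(c1ccc(OCc2ccccc2)cc1OCc1ccccc1)[C@@]12[C@@H](c3ccc(O[Si](C)(C)C(C)(C)C)cc3)[C@@H]1[C@H](c1ccc(OCc3ccccc3)cc1OCc1ccccc1)O[C@@H]2c1ccc(OCc2ccccc2)cc1
F3 | step 9 | bis-silyl ether: 23 in which both methine 4-hydroxyphenyl groups are tert-butyldimethylsilyl ethers | O=C(c1ccc(OCc2ccccc2)cc1OCc1ccccc1)[C@H]1[C@H]([C@@H](c2ccc(O[Si](C)(C)C(C)(C)C)cc2)c2c(O)c3c(c([C@H](c4ccc(O[Si](C)(C)C(C)(C)C)cc4)[C@H]4[C@H](C(=O)c5ccc(OCc6ccccc6)cc5OCc5ccccc5)[C@@H](c5ccc(OCc6ccccc6)cc5)O[C@H]4c4ccc(OCc5ccccc5)cc4OCc4ccccc4)c2O)O[C@H](c2ccc(O)cc2)[C@@H](O)C3)[C@H](c2ccc(OCc3ccccc3)cc2OCc2ccccc2)O[C@@H]1c1ccc(OCc2ccccc2)cc1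
F0 | step 11 | none | none
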